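**Assumptions (one line each)**
- Daucane numbering is used: C1 = quaternary ring-fusion carbon (C15 methyl), C2/C3 = CH2, C4 = carbinol carbon (iPr), C5 = ring-fusion CH, C6 = ester carbon, C7 = CH2, C8 (C14 methyl)/C9 = epoxide, C10 = CH2; β = face of C15. The target SMILES corresponds to (1R,4R,5S,6S,8R,9S): 4-OH β, H-5 α, 6-O α, epoxide α.
- Charette's (R,R)-dioxaborolane is assumed to show the same facial preference on the Z-trisubstituted allylic alcohol 4 as on cinnamyl alcohol.

**Retrosynthetic overview**
1. Target ⇒ phenol unmasking, C6 acylation and OH-directed α-epoxidation of 14; the epoxide is the last ring formed.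
2. 14 ⇒ C6 ketone 13 (internal hydride delivery from the 4β-OH) ⇒ isopropyl addition to a trans-fused 4-ketone (11).
3. The trans ring fusion (H-5 α) ⇒ stereospecific 1,2-hydride shift of syn-epoxy alcohol 10, made from dienone 8 by CBS reduction and directed epoxidation.
4. Key step: hydroazulene dienone 8 ⇒ cis-divinylcyclopropane 7 by Cope rearrangement. The seven-membered ring is grown onto a purchased cyclopentenone and the C1 quaternary centre comes from cyclopropane chirality, instead of the usual RCM or aldol closure of the cycloheptene.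
5. 7 ⇒ Charette cyclopropanation of Z-dienol 4 ⇐ Negishi union of 2-bromo-3-methylcyclopentenone (3) with (Z)-3-iodo-2-methylallyl alcohol (2). Ring order: cyclopentenone (bought) → cyclopropane → cycloheptadiene → epoxide.

**Route**

Step 1
Reactants: 1, prop-2-yn-1-ol
Product: 2, (Z)-3-iodo-2-methylprop-2-en-1-ol
Conditions: MeMgBr (3 equiv), CuI (10 mol%), THF, −10 °C → rt; then I2, −78 °C → rt
Reagents that add atoms: methylmagnesium bromide, C[Mg]Br; iodine, II
Why: Duboudin Cu-catalysed anti-carbomagnesiation of the propargylic alkoxide gives a chelated vinylmagnesium that is iodinated with retention, fixing the Z geometry (I cis to CH2OH).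

Step 2
Reactants: 2, (Z)-3-iodo-2-methylprop-2-en-1-ol; 3, 2-bromo-3-methylcyclopent-2-en-1-one
Product: 4, 2-[(1Z)-3-hydroxy-2-methylprop-1-en-1-yl]-3-methylcyclopent-2-en-1-one
Conditions: n-BuLi (1 equiv) then t-BuLi (2 equiv), Et2O, −78 °C; ZnCl2, THF; then 3, Pd2(dba)3/SPhos (3 mol%), THF, rt
Reagents that add atoms: none
Why: Negishi cross-coupling of the alkoxide-bearing (Z)-alkenylzinc with the α-bromoenone proceeds with retention of olefin geometry and tolerates the ketone.

Step 3
Reactants: 4
Product: 5, [(1S,2R)-1-methyl-2-(2-methyl-5-oxocyclopent-1-en-1-yl)cyclopropyl]methanol (CH2OH cis to the cyclopentenyl group)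
Conditions: Et2Zn, CH2I2, DME; (4R,5R)-2-butyl-N,N,N′,N′-tetramethyl-1,3,2-dioxaborolane-4,5-dicarboxamide (1.2 equiv), CH2Cl2, −10 °C → rt
Reagents that add atoms: diiodomethane, ICI
Why: Charette asymmetric Simmons–Smith cyclopropanation is hydroxyl-directed (the electron-poor enone olefin is untouched), is stereospecific for the Z olefin (cis cyclopropane), and the (R,R)-ligand selects the face giving (1S,2R).

Step 4
Reactants: 5
Product: 6, (1S,2R)-1-methyl-2-(2-methyl-5-oxocyclopent-1-en-1-yl)cyclopropane-1-carbaldehyde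
Conditions: Dess–Martin periodinane, NaHCO3, CH2Cl2, 0 °C; used cold and directly
Reagents that add atoms: none
Why: Dess–Martin oxidation of the primary alcohol gives an α-quaternary aldehyde that cannot epimerise; keeping it cold suppresses retro-Claisen to the dihydrooxepine.

Step 5
Reactants: 6
Product: 7, 3-methyl-2-[(1R,2R)-2-methyl-2-vinylcyclopropyl]cyclopent-2-en-1-one (vinyl cis to the cyclopentenyl group)
Conditions: Ph3PCH3Br, KHMDS, THF, −78 → 0 °C
Reagents that add atoms: methyltriphenylphosphonium bromide, C[P+](c1ccccc1)(c1ccccc1)c1ccccc1.[Br-]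
Why: Wittig methylenation is selective for the aldehyde over the hindered, conjugated tetrasubstituted enone carbonyl and leaves the cyclopropane stereocentres untouched.

Step 6 (key step)
Reactants: 7
Product: 8, (3aR)-3a,6-dimethyl-3,3a,4,7-tetrahydroazulen-1(2H)-one (daucane: C4 ketone, C5=C6 and C8=C9 olefins, C1 R)
Conditions: PhMe (0.01 M, BHT), sealed tube, 120 °C
Reagents that add atoms: none
Why: The cis-divinylcyclopropane–cycloheptadiene (Cope) rearrangement goes through the obligatory boat transition state, forms the C1–C10 bond and the seven-membered ring with both olefins in their final positions, and transfers the (1R,2R)-cyclopropane chirality to the C1 quaternary centre (R, worked out from the boat geometry); heating is needed because the C15 methyl is Z on the enone terminus.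

Step 7
Reactants: 8
Product: 9, (1S,3aR)-3a,6-dimethyl-1,2,3,3a,4,7-hexahydroazulen-1-ol (daucane: 4β-OH, 4S)
Conditions: (R)-Me-CBS (20 mol%), catecholborane, PhMe, −78 °C
Reagents that add atoms: none
Why: Corey–Bakshi–Shibata reduction is reagent-controlled (alkylidene carbon C5 = large group, CH2 = small), delivering hydride to the α face so the OH is β, and catecholborane at −78 °C does not hydroborate C8=C9.

Step 8
Reactants: 9
Product: 10, syn-epoxy alcohol: 5β,6β-epoxide of 9, spiro at C5 (daucane 1R,4S,5R,6R; epoxide oxygen on the same face as the 4-OH)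
Conditions: VO(acac)2 (5 mol%), t-BuOOH, CH2Cl2, 0 °C
Reagents that add atoms: tert-butyl hydroperoxide, CC(C)(C)OO
Why: Vanadium-catalysed hydroxyl-directed epoxidation delivers oxygen syn to the allylic OH (β face) and is chemoselective for the allylic olefin over the isolated C8=C9 olefin.

Step 9
Reactants: 10
Product: 11, (3aR,8R,8aS)-3a,6-dimethyl-8-(triethylsilyloxy)-3,3a,4,7,8,8a-hexahydroazulen-1(2H)-one (daucane: 4-ketone, H-5 α, 6β-OTES; trans-fused)
Conditions: TESOTf (1.5 equiv), i-Pr2NEt, 4 Å MS, CH2Cl2, −78 → −40 °C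
Reagents that add atoms: triethylsilyl triflate, CC[Si](CC)(CC)OS(=O)(=O)C(F)(F)F
Why: Jung non-aldol aldol (semipinacol) rearrangement: the silyl-activated tertiary C5–O bond opens as the anti-periplanar C4–H (α) migrates to C5 with inversion, so H-5 is set α (trans ring fusion) stereospecifically and C4 becomes the ketone.

Step 10
Reactants: 11
Product: 12, (3R,3aS,4R,8aR)-3-isopropyl-6,8a-dimethyl-1,2,3,3a,4,5,8,8a-octahydroazulene-3,4-diol (daucane 1R,4R,5S,6R)
Conditions: i-PrMgCl, CeCl3, THF, −78 → −40 °C; aq NH4Cl; then TBAF, THF, 0 °C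
Reagents that add atoms: isopropylmagnesium chloride, CC(C)[Mg]Cl
Why: Imamoto organocerium 1,2-addition (suppresses enolisation, β-elimination and reduction) occurs from the α face, anti to the C15 methyl and the axial 6β-OTES, giving 4β-OH/4α-iPr (4R); fluoride then removes the TES group.

Step 11
Reactants: 12
Product: 13, (3R,3aR,8aR)-3-hydroxy-3-isopropyl-6,8a-dimethyl-2,3,3a,5,8,8a-hexahydroazulen-4(1H)-one (daucane: 4β-OH, 6-ketone, H-5 α)
Conditions: Dess–Martin periodinane, NaHCO3, CH2Cl2, 0 °C
Reagents that add atoms: none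
Why: Dess–Martin oxidation touches only the secondary C6 alcohol, and the neutral conditions avoid retro-aldol, C5 epimerisation and conjugation of the β,γ-olefin (the trans-fused C5 epimer is in any case the more stable one because C6 then sits cis to OH and not to iPr).

Step 12
Reactants: 13
Product: 14, (3R,3aS,4S,8aR)-3-isopropyl-6,8a-dimethyl-1,2,3,3a,4,5,8,8a-octahydroazulene-3,4-diol (daucane 1R,4R,5S,6S)
Conditions: Me4NBH(OAc)3, MeCN/AcOH (1:1), −25 °C
Reagents that add atoms: none
Why: Evans–Saksena reduction: the borohydride bound to the 4β-oxygen can reach only the β face of the C6 carbonyl, so hydride enters β and the alcohol is 6α (1,3-anti diol, 6S), correcting C6.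

Step 13
Reactants: 14
Product: 15, 8α,9α-epoxy diol (daucane 1R,4R,5S,6S,8R,9S)
Conditions: VO(acac)2 (5 mol%), t-BuOOH, 2,6-lutidine (cat.), CH2Cl2, 0 °C → rt
Reagents that add atoms: tert-butyl hydroperoxide, CC(C)(C)OO
Why: Vanadium-catalysed epoxidation directed by the homoallylic 6α-OH (cyclohept-3-enol motif) delivers oxygen to the α face of C8=C9, which is also the face anti to the C15 methyl, setting C8 (R) and C9 (S).

Step 14
Reactants: 15; 16, 4-acetoxybenzoic acid
Product: 17, C6 4-acetoxybenzoate of 15
Conditions: EDC·HCl, DMAP, CH2Cl2, rt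
Reagents that add atoms: none (the acyl group comes from 16)
Why: Steglich esterification acylates the secondary C6-OH with retention, while the tertiary C4-OH and the epoxide are inert.

Step 15
Reactants: 17
Product: 18, target
Conditions: K2CO3 (0.2 equiv), MeOH, 0 °C, 15 min
Reagents that add atoms: none
Why: Chemoselective methanolysis of the aryl acetate is far faster than cleavage of the hindered secondary p-hydroxybenzoate, and mild base leaves the epoxide and all stereocentres intact.

**Compound list**

1 | prop-2-yn-1-ol | C#CCO | starting material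
2 | (Z)-3-iodo-2-methylprop-2-en-1-ol | OC/C(C)=C\I | intermediate
3 | 2-bromo-3-methylcyclopent-2-en-1-one | CC1=C(Br)C(=O)CC1 | starting material
4 | 2-[(1Z)-3-hydroxy-2-methylprop-1-en-1-yl]-3-methylcyclopent-2-en-1-one | OC/C(C)=C\C1=C(C)CCC1=O | intermediate
5 | [(1S,2R)-1-methyl-2-(2-methyl-5-oxocyclopent-1-en-1-yl)cyclopropyl]methanol | OC[C@@]1(C)C[C@H]1C2=C(C)CCC2=O | intermediate
6 | (1S,2R)-1-methyl-2-(2-methyl-5-oxocyclopent-1-en-1-yl)cyclopropane-1-carbaldehyde | O=C[C@@]1(C)C[C@H]1C2=C(C)CCC2=O | intermediate
7 | 3-methyl-2-[(1R,2R)-2-methyl-2-vinylcyclopropyl]cyclopent-2-en-1-one | C=C[C@@]1(C)C[C@H]1C2=C(C)CCC2=O | intermediate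
8 | (3aR)-3a,6-dimethyl-3,3a,4,7-tetrahydroazulen-1(2H)-one | O=C1CC[C@]2(C)CC=C(C)CC=C12 | intermediate
9 | (1S,3aR)-3a,6-dimethyl-1,2,3,3a,4,7-hexahydroazulen-1-ol | O[C@H]1CC[C@]2(C)CC=C(C)CC=C12 | intermediate
10 | syn-epoxy alcohol (daucane 1R,4S,5R,6R; 5β,6β-epoxide, 4β-OH) | O[C@H]1CC[C@]2(C)CC=C(C)C[C@H]3O[C@@]123 | intermediate
11 | (3aR,8R,8aS)-3a,6-dimethyl-8-(triethylsilyloxy)-3,3a,4,7,8,8a-hexahydroazulen-1(2H)-one | O=C1CC[C@]2(C)CC=C(C)C[C@@H](O[Si](CC)(CC)CC)[C@@H]12 | intermediate
12 | (3R,3aS,4R,8aR)-3-isopropyl-6,8a-dimethyl-1,2,3,3a,4,5,8,8a-octahydroazulene-3,4-diol (daucane 1R,4R,5S,6R) | CC(C)[C@]1(O)CC[C@]2(C)CC=C(C)C[C@@H](O)[C@H]21 | intermediate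
13 | 4β-hydroxydauc-8-en-6-one (daucane 1R,4R,5R) | CC(C)[C@]1(O)CC[C@]2(C)CC=C(C)CC(=O)[C@H]21 | intermediate
14 | (3R,3aS,4S,8aR)-3-isopropyl-6,8a-dimethyl-1,2,3,3a,4,5,8,8a-octahydroazulene-3,4-diol (daucane 1R,4R,5S,6S) | CC(C)[C@]1(O)CC[C@]2(C)CC=C(C)C[C@H](O)[C@H]21 | intermediate
15 | 8α,9α-epoxy diol (daucane 1R,4R,5S,6S,8R,9S) | CC(C)[C@]1(O)CC[C@]2(C)C[C@@H]3O[C@]3(C)C[C@H](O)[C@H]21 | intermediate
16 | 4-acetoxybenzoic acid | CC(=O)Oc1ccc(cc1)C(O)=O | starting material
17 | 4′-O-acetyl derivative of the target | CC(C)[C@]1(O)CC[C@]2(C)C[C@@H]3O[C@]3(C)C[C@H](OC(=O)c3ccc(OC(C)=O)cc3)[C@H]21 | intermediate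
18 | target | CC(C)[C@]1(O)CC[C@]2(C)C[C@@H]3O[C@]3(C)C[C@H](OC(=O)c3ccc(O)cc3)[C@H]21 | target

**Totals**
- Total step count: 15
- Longest linear sequence: 15 steps (1 → 18); 3 and 16 are purchased.

**Three steps most likely to fail, with fallbacks**
1. Step 6 (Cope rearrangement). The Z-methyl on a fully substituted terminus raises the barrier, and prolonged heating risks cyclopropane homolysis with loss of ee. Fallback: abandon the pericyclic ring construction; set C1 by Cu-catalysed asymmetric conjugate addition of an allyl-type nucleophile to 3-methylcyclopent-2-enone with aldol trapping by 3-methylbut-3-enal, and close C8=C9 by ring-closing metathesis.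
2. Step 9 (non-aldol aldol hydride shift). The developing C5 cation sits next to quaternary C1 and could divert to Wagner–Meerwein shift or elimination. Fallback: skip steps 7–9 and install the C6 oxygen on enone 8 by Cu-catalysed conjugate borylation/oxidation (B2pin2, CuCl/bisphosphine, MeOH; NaBO3), then correct C5 by equilibration at the stage of ketone 13, where the trans-fused epimer is favoured.
3. Step 12 (directed reduction). The directing alcohol is tertiary and hydride must enter syn-axial to the C15 methyl. Fallback: drop the oxidation/reduction pair; invert C6 of 12 directly by Mitsunobu esterification with 16 (this also installs the ester), then epoxidise with mCPBA under substrate control (α face, anti to C15) and deacetylate.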